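Retrosynthetic cuts, in order: (a) the C5–CH= bond of the acrylic acid (Heck); (b) the CH2–O bond of the p-coumarate ester (Mitsunobu with unprotected p-coumaric acid); (c) together, the ring bond O1–C2 and the bond from Cα to the oxymethyl carbon, leading back to 4-bromo-2-[(Z)-but-2-enyl]phenol, CO and methanol; (d) the Z-alkene (Wittig) and the aryl–C3 bond (Claisen).
Enabling feature (benzofuran numbering; Cα is the methyl-bearing side-chain carbon): in the dihydrofuran ring O1 sits on C2, and the oxymethyl carbon sits on the adjacent exocyclic Cα. C2 and Cα are therefore the two ends of a former C=C bond that lies one CH2 (C3) from the arene carbon ortho to the phenol oxygen, and O1 and one carbon atom are what has been added across it.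
Forward: the benzene ring is bought. O-allylation and Claisen rearrangement bring in C3 and C2, and ozonolysis with Z-Wittig olefination complete the butenyl chain. The dihydrofuran ring then closes with uptake of CO, and ester reduction, Mitsunobu esterification and a Heck reaction finish the two chain ends.
Stereochemistry: both stereocentres arise in the ring closure. The absolute sense comes from a chiral bis(oxazoline) ligand on palladium, and the relative (syn O1/CH3) sense comes from the Z-alkene through syn-oxypalladation and retentive CO insertion. One E-alkene is bought with p-coumaric acid and the other comes from the Heck step.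

Key step: step 5

Assumption: the sense of induction of the BOXAX ligand on a (Z)-1,2-disubstituted alkene is not established, so the route is written with the ligand defined as whichever of its two equally accessible enantiomers gives the (2S) series.

Step 1
Reactants: 1 4-bromophenol; 2 allyl bromide
Product: 3 allyl 4-bromophenyl ether
Conditions: K2CO3, acetone, reflux
Reagents that add atoms: none
Why: Williamson ether synthesis, in which the phenoxide formed by K2CO3 displaces bromide from the unhindered allylic halide at oxygen.

Step 2
Reactants: 3 allyl 4-bromophenyl ether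
Product: 5 2-allyl-4-bromophenol, via dienone 4 (not isolated)
Conditions: PhNEt2, 200 °C
Reagents that add atoms: none
Why: Aromatic Claisen rearrangement, a [3,3]-sigmatropic shift to one of the two equivalent ortho positions (the para position is blocked by bromine), gives dienone 4, which tautomerises to the phenol.

Step 3
Reactants: 5 2-allyl-4-bromophenol
Product: 8 5-bromo-2,3-dihydro-1-benzofuran-2-ol (racemic lactol), via ozonide 6 (not isolated), via hydroxy aldehyde 7 (not isolated)
Conditions: O3, CH2Cl2, −78 °C; then Me2S, −78 °C to rt
Reagents that add atoms: ozone [O-][O+]=O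
Why: Ozonolysis with reductive work-up, in which the terminal alkene reacts with ozone far faster than the bromine-deactivated phenol ring, Me2S reduces ozonide 6 to aldehyde 7, and 7 closes by itself to the five-membered lactol, whose stereocentre is lost again in step 4.

Step 4
Reactants: 8 5-bromo-2,3-dihydro-1-benzofuran-2-ol
Product: 9 4-bromo-2-[(2Z)-but-2-en-1-yl]phenol
Conditions: EtPPh3Br (2.6 equiv), NaN(SiMe3)2 (2.5 equiv), THF, 0 °C; then 8, −78 °C to rt
Reagents that add atoms: ethyltriphenylphosphonium bromide CC[P+](c1ccccc1)(c1ccccc1)c1ccccc1.[Br-]
Why: Wittig olefination, in which base opens lactol 8 to the phenoxide of aldehyde 7 and the non-stabilised ylide under lithium-free kinetic control should give the (Z)-alkene.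

Step 5
Reactants: 9 4-bromo-2-[(2Z)-but-2-en-1-yl]phenol
Product: 12 methyl (2R)-2-[(2S)-5-bromo-2,3-dihydro-1-benzofuran-2-yl]propanoate, via alkylpalladium 10 (not isolated), via acylpalladium 11 (not isolated)
Conditions: Pd(OCOCF3)2 (10 mol %), iPr-BOXAX [2,2'-bis(4-isopropyl-4,5-dihydrooxazol-2-yl)-1,1'-binaphthyl, axis and oxazoline centres of like configuration] (20 mol %; the enantiomer that delivers 12), p-benzoquinone (2 equiv), CO (1 atm), MeOH, 0 °C to rt
Reagents that add atoms: carbon monoxide [C-]#[O+]; methanol CO
Why: Proposed new method: The phenol oxygen and the (Z)-alkene of 9 bind side by side to the ligand-bound divalent palladium, the alkene inserts into the Pd–O bond (syn-oxypalladation) and so closes O1–C2 to give 10, CO takes the freed site and inserts with retention at Cα to give 11, methanol cleaves 11 to 12, and p-benzoquinone brings the zerovalent palladium back to the divalent state. The closest known reaction types are the enantioselective Wacker-type cyclisation/carbonylation/methanolysis domino of o-alkenylphenols with 1,1-disubstituted alkenes, run with these same reagents, and the stereospecific intramolecular alkoxycarbonylation of 1,2-disubstituted hydroxyalkenes; new is their union on a phenol whose alkylpalladium intermediate carries β-hydrogens and a second stereocentre. The dihydrofuran ring closes 5-exo-trig, since the single carbon C3 between arene and alkene lets the palladium-bound oxygen reach C2 in a planar four-centre insertion but not Cα (6-endo). C2 (S) is controlled by the twofold-symmetric ligand, which should admit the alkene with its C2-Si/Cα-Re face towards palladium, and Cα (R in 12) is controlled by the Z geometry of 9 together with syn addition and retentive CO insertion, so that the syn O1/CH3 relationship of the target follows from the alkene geometry alone. The step needs syn and not anti attack, which the chloride-free trifluoroacetate salt and the chelating ligand secure (deuterium labelling of o-allylphenol cyclisations has tied syn addition to such conditions and anti addition to added chloride), and it needs CO capture of 10 to outrun β-hydride elimination to the 2-vinyl or 2-ethylidene ethers, which CO saturation, low temperature and the quinone as hydride scavenger favour. The C5–Br bond should survive because zerovalent palladium is reoxidised by the quinone much faster than it can insert into an electron-rich aryl bromide at room temperature, and the bromine para to the hydroxyl makes the phenol less prone to oxidation without blocking its coordination.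

Step 6
Reactants: 12 methyl (2R)-2-[(2S)-5-bromo-2,3-dihydro-1-benzofuran-2-yl]propanoate
Product: 13 (2S)-2-[(2S)-5-bromo-2,3-dihydro-1-benzofuran-2-yl]propan-1-ol
Conditions: LiBH4, THF, 0 °C to rt; aq. NH4Cl
Reagents that add atoms: none
Why: Ester reduction with LiBH4, which leaves the aryl bromide alone and is too weakly basic to epimerise Cα or to expel the β-aryloxide by E1cB, so both stereocentres pass through unchanged (the descriptor at Cα changes from R to S only through the priority rules).

Step 7
Reactants: 13 (2S)-2-[(2S)-5-bromo-2,3-dihydro-1-benzofuran-2-yl]propan-1-ol; 14 (E)-p-coumaric acid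
Product: 15 (2S)-2-[(2S)-5-bromo-2,3-dihydro-1-benzofuran-2-yl]propyl (E)-3-(4-hydroxyphenyl)prop-2-enoate
Conditions: PPh3, DIAD, THF, 0 °C to rt
Reagents that add atoms: none
Why: Mitsunobu esterification, in which only the carboxylic acid of 14 (about five pKa units more acidic than its phenol) is deprotonated by the betaine, so the carboxylate is alkylated at the activated primary, non-stereogenic carbon and no phenol protection is needed.

Step 8
Reactants: 15 (2S)-2-[(2S)-5-bromo-2,3-dihydro-1-benzofuran-2-yl]propyl (E)-3-(4-hydroxyphenyl)prop-2-enoate; 16 acrylic acid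
Product: 17 (E)-3-{(2S)-2-[(2S)-1-{[(E)-3-(4-hydroxyphenyl)prop-2-enoyl]oxy}propan-2-yl]-2,3-dihydro-1-benzofuran-5-yl}prop-2-enoic acid (target)
Conditions: Pd(OAc)2 (5 mol %), P(o-tol)3 (15 mol %), Et3N, DMF, 95 °C; dilute aq. HCl work-up
Reagents that add atoms: none
Why: Mizoroki–Heck reaction, in which oxidative addition into the C5–Br bond, regioselective insertion of the monosubstituted acrylic acid (much faster than insertion of the 1,2-disubstituted coumarate alkene) and syn β-hydride elimination should give the (E)-acrylic acid directly, without touching the stereocentres.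

Compound list
1 | 4-bromophenol | Oc1ccc(Br)cc1 | starting material
2 | allyl bromide (3-bromoprop-1-ene) | C=CCBr | starting material
3 | allyl 4-bromophenyl ether (1-bromo-4-(prop-2-enyloxy)benzene) | C=CCOc1ccc(Br)cc1 | intermediate
4 | 4-bromo-6-(prop-2-enyl)cyclohexa-2,4-dien-1-one (racemic) | O=C1C=CC(Br)=CC1CC=C | intermediate
5 | 2-allyl-4-bromophenol | C=CCc1cc(Br)ccc1O | intermediate
6 | 4-bromo-2-[(1,2,4-trioxolan-3-yl)methyl]phenol (racemic ozonide) | Oc1ccc(Br)cc1CC1OCOO1 | intermediate
7 | (5-bromo-2-hydroxyphenyl)acetaldehyde | O=CCc1cc(Br)ccc1O | intermediate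
8 | 5-bromo-2,3-dihydro-1-benzofuran-2-ol (racemic lactol) | OC1Cc2cc(Br)ccc2O1 | intermediate
9 | 4-bromo-2-[(2Z)-but-2-en-1-yl]phenol | C/C=C\Cc1cc(Br)ccc1O | intermediate
10 | {(1R)-1-[(2S)-5-bromo-2,3-dihydro-1-benzofuran-2-yl]ethyl}palladium trifluoroacetate (bis(oxazoline) ligand on palladium not drawn) | C[C@@H]([Pd]OC(=O)C(F)(F)F)[C@@H]1Cc2cc(Br)ccc2O1 | intermediate
11 | {(2R)-2-[(2S)-5-bromo-2,3-dihydro-1-benzofuran-2-yl]propanoyl}palladium trifluoroacetate (bis(oxazoline) ligand on palladium not drawn) | C[C@@H](C(=O)[Pd]OC(=O)C(F)(F)F)[C@@H]1Cc2cc(Br)ccc2O1 | intermediate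
12 | methyl (2R)-2-[(2S)-5-bromo-2,3-dihydro-1-benzofuran-2-yl]propanoate | C[C@@H](C(=O)OC)[C@@H]1Cc2cc(Br)ccc2O1 | intermediate
13 | (2S)-2-[(2S)-5-bromo-2,3-dihydro-1-benzofuran-2-yl]propan-1-ol | C[C@@H](CO)[C@@H]1Cc2cc(Br)ccc2O1 | intermediate
14 | (E)-p-coumaric acid ((E)-3-(4-hydroxyphenyl)prop-2-enoic acid) | O=C(O)/C=C/c1ccc(O)cc1 | starting material
15 | (2S)-2-[(2S)-5-bromo-2,3-dihydro-1-benzofuran-2-yl]propyl (E)-3-(4-hydroxyphenyl)prop-2-enoate | C[C@@H](COC(=O)/C=C/c1ccc(O)cc1)[C@@H]1Cc2cc(Br)ccc2O1 | intermediate
16 | acrylic acid | C=CC(=O)O | starting material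
17 | (E)-3-{(2S)-2-[(2S)-1-{[(E)-3-(4-hydroxyphenyl)prop-2-enoyl]oxy}propan-2-yl]-2,3-dihydro-1-benzofuran-5-yl}prop-2-enoic acid | C[C@@H](COC(=O)/C=C/c1ccc(O)cc1)[C@@H]1Cc2cc(/C=C/C(=O)O)ccc2O1 | target

Total step count: 8. Longest linear sequence: 8 steps (1 to 17).

Steps most likely to fail

Step 5 (the labelled step).
- What may go wrong: the ligand discriminates poorly between the faces of the slim 1,2-disubstituted alkene. β-Hydride elimination may outrun CO capture. Some material may leak into anti-oxypalladation, which would erode the syn relationship.
- Fallback by known chemistry, from 1 back to 13: ortho-iodination of 1 (NIS, TsOH, MeCN) should give 4-bromo-2-iodophenol F1.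
- Enantioselective palladium-catalysed heteroannulation of isoprene then follows (Pd2(dba)3, chiral sulfinamide-phosphine or phosphoramidite ligand, Na2CO3), selective for C–I over C–Br. Heck insertion at the unsubstituted vinyl terminus forms the aryl–C3 bond, and the phenoxide closes O1–C2 on the π-allylpalladium in the Tsuji–Trost manner. This should give (2S)-5-bromo-2-(prop-1-en-2-yl)-2,3-dihydro-1-benzofuran F2.
- RhCl(PPh3)3-catalysed hydroboration with catecholborane is the variant known to give the syn 2-methyl-1,3-dioxygen pattern from 1,1-disubstituted alkenes beside an allylic C–O stereocentre. It should give 2-{(2S)-2-[(2S)-5-bromo-2,3-dihydro-1-benzofuran-2-yl]propyl}-1,3,2-benzodioxaborole F3, which NaOH/H2O2 oxidises to 13.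

Step 4.
- What may go wrong: the basic ylide enolises the arylacetaldehyde, with self-condensation, in competition with olefination, and the alkene geometry drifts towards E.
- Fallback, from 5 back to 9 (this also bypasses step 3): stereoretentive cross-metathesis of 5 with excess (Z)-but-2-ene, using Ru(=CH-C6H4-2-OiPr)(SIMes)(S2C6H2Cl2-3,6) in THF at rt. The Z geometry of the butene is carried over to the product without any aldehyde stage. New compounds on this way: none F0.

Step 8.
- What may go wrong: oxidative addition of the electron-rich aryl bromide is sluggish in the presence of carboxylate and phenoxide, and the coumarate alkene is arylated in competition.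
- Fallback, from 13 back to 17, which changes the order of events and masks the acid: the Heck reaction is run on 13, before any coumarate is present, with tert-butyl acrylate (Pd(OAc)2, P(o-tol)3, Et3N, DMF, 100 °C). It should give tert-butyl (E)-3-{(2S)-2-[(2S)-1-hydroxypropan-2-yl]-2,3-dihydro-1-benzofuran-5-yl}prop-2-enoate F4.
- Mitsunobu esterification of this alcohol with 14 (PPh3, DIAD, THF) should give the tert-butyl ester of the target F5. Acidolysis (CF3CO2H, Et3SiH, CH2Cl2, 0 °C to rt) then releases 17 and leaves the primary coumarate ester intact.

Further compounds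
F1 | step 5 | 4-bromo-2-iodophenol | Oc1ccc(Br)cc1I
F2 | step 5 | (2S)-5-bromo-2-(prop-1-en-2-yl)-2,3-dihydro-1-benzofuran | C=C(C)[C@@H]1Cc2cc(Br)ccc2O1
F3 | step 5 | 2-{(2S)-2-[(2S)-5-bromo-2,3-dihydro-1-benzofuran-2-yl]propyl}-1,3,2-benzodioxaborole | C[C@@H](CB1Oc2ccccc2O1)[C@@H]1Cc2cc(Br)ccc2O1
F0 | step 4 | none | none
F4 | step 8 | tert-butyl (E)-3-{(2S)-2-[(2S)-1-hydroxypropan-2-yl]-2,3-dihydro-1-benzofuran-5-yl}prop-2-enoate | C[C@@H](CO)[C@@H]1Cc2cc(/C=C/C(=O)OC(C)(C)C)ccc2O1
F5 | step 8 | tert-butyl ester of the target | C[C@@H](COC(=O)/C=C/c1ccc(O)cc1)[C@@H]1Cc2cc(/C=C/C(=O)OC(C)(C)C)ccc2O1
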